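**Plan**
1. Locants: seven-membered ring C1 (CHMe)–C2–C3–C4 (C–OH)–C5 (CH)–C9 (C=O)–C10 (quaternary). Five-membered ring C4–C5–C6–C7 (CHOH)–C8 (CMe2). Side chain C11–C12 on C10, then the butenolide.
2. Retrosynthetic cuts, in order: C12–butenolide (Negishi coupling); C7–H; the C4–O/C5–H pair (epoxide); one C8–CH3; the C4–C5 bond with C4–C9 restored (photochemical reorganisation); C9–O (phenol oxidation); C1–CH3; C10–C11.
3. Enabling feature: C9, C5, C6, C7, C8 and C4 are the six carbons of an ortho-methylphenol ring (OH on C7, Me on C8, C9 para to the OH). This ring is fused along C4–C9 to a cyclohexane (ring B) that already holds C10, C1, C2 and C3. Oxidation at C9 gives a cross-conjugated quinol dienone, and light can contract the dienone ring and enlarge ring B in one event.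
4. Forward order: the 6/6 tetralin is bought, C10 and C1 are substituted, and the phenol is dearomatised. Irradiation turns 6/6 into 5/7, the cyclopentane is then functionalised, and the butenolide is joined in the penultimate step.
5. Stereochemistry: C10 comes from an asymmetric phase-transfer alkylation and C1 from OH-directed hydrogenation. C4 comes from epoxidation anti to the pseudo-axial C10 methyl, C5 from enolate protonation (trans-fused ketol), and C7 from hydride delivery directed by the C4 hydroxyl.

Key step: step 10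

Assumption: the cinchonidine-derived ammonium salt is taken to give the (R)-ketone 7, by analogy with alkylations of related 1-methyl-2-tetralones. If the sense proved opposite, the pseudo-enantiomeric cinchonine-derived salt would be used.

**Route**

Step 1
Reactants: 1 6-methoxy-5-methyl-1-tetralone
Product: 3 7-methoxy-4,8-dimethyl-1,2-dihydronaphthalene, via tertiary benzylic alcohol 2 (not isolated)
Conditions: MeMgBr, THF, 0 °C to rt; then 2 M HCl, rt
Reagents that add atoms: methylmagnesium bromide, C[Mg]Br
Why: Grignard 1,2-addition brings in the future C10 methyl group, and the para-methoxy-stabilised tertiary benzylic alcohol should lose water on acidic work-up (E1 dehydration) to give the endocyclic C10=C1 styrene.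

Step 2
Reactants: 3 7-methoxy-4,8-dimethyl-1,2-dihydronaphthalene
Product: 5 6-methoxy-1,5-dimethyl-3,4-dihydronaphthalen-2(1H)-one (racemic), via benzylic epoxide 4 (not isolated)
Conditions: mCPBA, CH2Cl2/aq NaHCO3, 0 °C; crude epoxide, BF3·OEt2 (cat.), CH2Cl2, −20 °C
Reagents that add atoms: mCPBA, OOC(=O)c1cccc(Cl)c1
Why: Prilezhaev epoxidation of the electron-rich styrene followed by Meinwald rearrangement, in which the epoxide opens to the C10 cation stabilised by the para methoxy group and a 1,2-hydride shift places the carbonyl on C1.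

Step 3
Reactants: 5 6-methoxy-1,5-dimethyl-3,4-dihydronaphthalen-2(1H)-one; 6 tert-butyl bromoacetate
Product: 7 tert-butyl 2-[(1R)-6-methoxy-1,5-dimethyl-2-oxo-1,2,3,4-tetrahydronaphthalen-1-yl]acetate
Conditions: N-[4-(trifluoromethyl)benzyl]cinchonidinium bromide (10 mol %), 50% aq NaOH, toluene, 0 °C, argon
Reagents that add atoms: none
Why: Asymmetric phase-transfer alkylation of the aryl-conjugated enolate of a 1-methyl-2-tetralone with a reactive α-bromo ester, in which the tight ion pair with the chiral ammonium cation shields one enolate face and sets quaternary C10 (R here), with recrystallisation of 7 foreseen to reach enantiopurity.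

Step 4
Reactants: 7 keto ester
Product: 8 tert-butyl 2-[(1S)-6-methoxy-1,5-dimethyl-2-methylidene-1,2,3,4-tetrahydronaphthalen-1-yl]acetate
Conditions: Ph3PCH3Br, KOt-Bu, toluene/THF, rt to 60 °C
Reagents that add atoms: methyltriphenylphosphonium bromide, C[P+](c1ccccc1)(c1ccccc1)c1ccccc1.[Br-]
Why: Wittig methylenation with the small unstabilised ylide is the standard way to olefinate an α-quaternary ketone, the tert-butyl ester is inert to it, C10 cannot epimerise, and the descriptor changes only because the CIP ranking changes.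

Step 5
Reactants: 8 methylidene ester
Product: 9 2-[(1S)-6-methoxy-1,5-dimethyl-2-methylidene-1,2,3,4-tetrahydronaphthalen-1-yl]ethan-1-ol
Conditions: LiAlH4, THF, 0 °C
Reagents that add atoms: none
Why: Hydride reduction of the ester to the primary alcohol leaves the isolated alkene and the anisole untouched and frees the hydroxyl group needed to direct the next step.

Step 6
Reactants: 9 methylidene alcohol
Product: 10 2-[(1S,2R)-6-methoxy-1,2,5-trimethyl-1,2,3,4-tetrahydronaphthalen-1-yl]ethan-1-ol
Conditions: H2 (1 atm), [Ir(cod)(PCy3)(py)]PF6 (5 mol %), CH2Cl2, rt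
Reagents that add atoms: none
Why: Hydroxyl-directed homogeneous hydrogenation, in which the hydroxyethyl arm on the α face binds the cationic iridium centre and hydrogen is delivered to C1 from that face, so the new C1 methyl group ends up β and cis to the C10 methyl group (C1 = R).

Step 7
Reactants: 10 methyl ether alcohol
Product: 11 (5S,6R)-5-(2-hydroxyethyl)-1,5,6-trimethyl-5,6,7,8-tetrahydronaphthalen-2-ol
Conditions: NaSEt, DMF, 130 °C; aq HCl work-up
Reagents that add atoms: none
Why: SN2 demethylation of the aryl methyl ether by thiolate releases the phenoxide as leaving group, and the aliphatic alkoxide formed alongside is only a spectator.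

Step 8
Reactants: 11 phenol alcohol
Product: 12 (5S,6R)-5-{2-[(tert-butyldiphenylsilyl)oxy]ethyl}-1,5,6-trimethyl-5,6,7,8-tetrahydronaphthalen-2-ol
Conditions: TBDPSCl (1.05 equiv), imidazole, CH2Cl2, 0 °C
Reagents that add atoms: tert-butyldiphenylsilyl chloride, CC(C)(C)[Si](Cl)(c1ccccc1)c1ccccc1
Why: Chemoselective silylation of the unhindered primary alcohol over the ortho-methyl-flanked phenol, the bulky silyl ether being chosen because its oxygen is too hindered and too weakly nucleophilic to intercept the cationic intermediate of the next step through a five-membered ring.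

Step 9
Reactants: 12 silyl ether phenol
Product: 13 (4aS,5S,6R)-5-{2-[(tert-butyldiphenylsilyl)oxy]ethyl}-4a-hydroxy-1,5,6-trimethyl-5,6,7,8-tetrahydronaphthalen-2(4aH)-one
Conditions: PhI(OAc)2, MeCN/H2O, 0 °C
Reagents that add atoms: water, O
Why: Hydroxylative phenol dearomatisation with a trivalent iodine oxidant, in which water adds para to the oxygen at C9 (no quinone methide can form because C10 bears no hydrogen), attack anti to the pseudo-axial C10 methyl group should place the OH α, and this configuration is of no consequence because C9 becomes trigonal in step 10 and C5 is planarised in step 11.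

Step 10
Reactants: 13 para-quinol dienone
Product: 15 (3aR,5S,6R)-5-{2-[(tert-butyldiphenylsilyl)oxy]ethyl}-1,5,6-trimethyl-3,3a,5,6,7,8-hexahydroazulene-2,4-dione, via cyclopropyl oxyallyl zwitterion 14 (not isolated)
Conditions: hν (365 nm), degassed AcOH/H2O/MeCN, argon, 20 °C
Reagents that add atoms: none
Why: Proposed new method: excitation of the cross-conjugated dienone should bond the two β-carbons C4 and C5 and, after demotion, give zwitterion 14, in which a C4–C5–C9 cyclopropane adjoins an oxyallyl cation spread over C6–C7–C8; the C4–C9 bond then opens toward the cationic terminus C8, the charge arriving at C9 is quenched at once by its own hydroxyl group (C9=O), and the remaining dienolate takes up a proton at C6. The closest known reaction type is the santonin-type photorearrangement of 4,4-dialkyl cyclohexadienones in aqueous acetic acid to 5/7-fused hydroxy ketones, where external water plays the part taken here by the internal OH; a 4-hydroxy dienone has not been shown to follow this course. The five-membered ring is closed by the β,β′ bonding (closure of the five-carbon array C4–C8–C7–C6–C5), whereas the seven-membered ring is not closed by a new bond but arises from ring B when the shared C4–C9 bond breaks. The only new stereocentre, C5, is controlled by C9: ring B must stay cis-fused to the cyclopropane, which forces the hydroxyl group endo and makes C9 fold toward the α face, so H5 is β (3aR), a labile centre that is erased in step 11. The selectivity needed is cleavage of C4–C9 rather than C5–C9 (the latter would lead to a spiro[4.5]decane), and it is secured by the C8 methyl group, which localises positive charge on C8 and makes the emerging C4=C8 bond tetrasubstituted. Irradiation at 365 nm addresses the long-wavelength tail of the dienone and should spare the cyclopentenone product and the phenyl groups on silicon.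

Step 11
Reactants: 15 hydroazulene enedione
Product: 17 (5S,6R)-5-{2-[(tert-butyldiphenylsilyl)oxy]ethyl}-1,1,5,6-tetramethyl-1,3,5,6,7,8-hexahydroazulene-2,4-dione, via potassium dienolate 16 (not isolated)
Conditions: KOt-Bu (1.05 equiv), THF/t-BuOH, 0 °C; then MeI, 0 °C
Reagents that add atoms: iodomethane, CI
Why: Deconjugative α-alkylation of an extended enolate, in which the doubly activated C5–H (α to C9=O and γ to the C7 enone) is removed selectively by one equivalent of base and methylation should occur at C8 rather than C5 because C5 is shielded by the C9 carbonyl and quaternary C10, moving the alkene to C4=C5.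

Step 12
Reactants: 17 C4=C5 enone
Product: 18 (3aR,5S,6R,8aS)-5-{2-[(tert-butyldiphenylsilyl)oxy]ethyl}-3a,8a-epoxy-1,1,5,6-tetramethyloctahydroazulene-2,4-dione
Conditions: DMDO (acetone solution), CH2Cl2, 0 °C to rt
Reagents that add atoms: dimethyldioxirane, CC1(C)OO1
Why: Dioxirane epoxidation of a tetrasubstituted enone under neutral conditions avoids base-induced migration of the alkene toward C6, and because the favoured chair-like cycloheptenone conformer has the C1 methyl and the side chain pseudo-equatorial and the C10 methyl pseudo-axial on the β face, oxygen should arrive from the α face and fix C4.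

Step 13
Reactants: 18 α,β-epoxy ketone
Product: 19 (3aR,5S,6R,8aR)-5-{2-[(tert-butyldiphenylsilyl)oxy]ethyl}-8a-hydroxy-1,1,5,6-tetramethyloctahydroazulene-2,4-dione
Conditions: SmI2 (2.2 equiv), THF/MeOH, −78 °C
Reagents that add atoms: none
Why: Reductive opening of an α,β-epoxy ketone with SmI2, in which the C9 ketyl expels the C5–O bond and keeps C4–O (α), and the samarium enolate is protonated at C5 from the β face anti to the bulky samarium alkoxide, giving the trans-fused ketol that is also expected to be the more stable C5 epimer, so later enolisation should not erode it.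

Step 14
Reactants: 19 silyl ether ketol
Product: 20 (3aR,5S,6R,8aR)-8a-hydroxy-5-(2-hydroxyethyl)-1,1,5,6-tetramethyloctahydroazulene-2,4-dione
Conditions: HF·pyridine, THF/pyridine, 0 °C to rt
Reagents that add atoms: none
Why: Fluoride-induced desilylation in a mildly acidic medium avoids the basic conditions under which the β-hydroxy ketone could undergo retro-aldol cleavage or dehydration.

Step 15
Reactants: 20 primary alcohol
Product: 21 (3aR,5S,6R,8aR)-8a-hydroxy-5-(2-iodoethyl)-1,1,5,6-tetramethyloctahydroazulene-2,4-dione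
Conditions: I2, PPh3, imidazole, CH2Cl2, 0 °C
Reagents that add atoms: iodine, II
Why: Appel-type iodination acts only on the primary alcohol because the other hydroxyl group is tertiary and flanked by CMe2, and keeping C7 as a ketone at this stage removes any competition from a secondary alcohol.

Step 16
Reactants: 21 primary iodide; 22 4-bromofuran-2(5H)-one
Product: 24 4-{2-[(3aR,5S,6R,8aR)-8a-hydroxy-1,1,5,6-tetramethyl-2,4-dioxodecahydroazulen-5-yl]ethyl}furan-2(5H)-one, via alkylzinc iodide 23 (not isolated)
Conditions: Zn dust, LiCl, THF, 25 °C; then 22, Pd(OAc)2 (5 mol %), SPhos, THF, 25 °C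
Reagents that add atoms: none
Why: Negishi sp3–sp2 coupling, in which zinc inserts into the primary C–I bond, the alkylzinc iodide tolerates ketones and is protonated only slowly by a hindered tertiary alcohol, the β-bromo butenolide adds readily to zerovalent palladium, and the neutral medium spares the ketol.

Step 17
Reactants: 24 7-ketone
Product: 25 4-{2-[(2R,3aR,5S,6R,8aR)-2,8a-dihydroxy-1,1,5,6-tetramethyl-4-oxodecahydroazulen-5-yl]ethyl}furan-2(5H)-one (target)
Conditions: Me4NBH(OAc)3, MeCN/AcOH, −20 °C
Reagents that add atoms: none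
Why: Evans–Saksena reduction, in which ligand exchange at the C4 hydroxyl group and intramolecular hydride delivery to the α face of C7 give the 1,3-anti diol (C7–OH β, R), while the C9 ketone flanked by quaternary C10 and tertiary C5 and the butenolide should remain untouched.

**Compound list**
1 | 6-methoxy-5-methyl-3,4-dihydronaphthalen-1(2H)-one | COc1ccc2c(c1C)CCCC2=O | starting material
2 | 6-methoxy-1,5-dimethyl-1,2,3,4-tetrahydronaphthalen-1-ol (racemic) | COc1ccc2c(c1C)CCCC2(C)O | intermediate
3 | 7-methoxy-4,8-dimethyl-1,2-dihydronaphthalene | COc1ccc2c(c1C)CCC=C2C | intermediate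
4 | 5-methoxy-4,7b-dimethyl-1a,2,3,7b-tetrahydronaphtho[1,2-b]oxirene (racemic) | COc1ccc2c(c1C)CCC3OC23C | intermediate
5 | 6-methoxy-1,5-dimethyl-3,4-dihydronaphthalen-2(1H)-one (racemic) | COc1ccc2c(c1C)CCC(=O)C2C | intermediate
6 | tert-butyl bromoacetate | BrCC(=O)OC(C)(C)C | starting material
7 | tert-butyl 2-[(1R)-6-methoxy-1,5-dimethyl-2-oxo-1,2,3,4-tetrahydronaphthalen-1-yl]acetate | COc1ccc2c(c1C)CCC(=O)[C@]2(C)CC(=O)OC(C)(C)C | intermediate
8 | tert-butyl 2-[(1S)-6-methoxy-1,5-dimethyl-2-methylidene-1,2,3,4-tetrahydronaphthalen-1-yl]acetate | COc1ccc2c(c1C)CCC(=C)[C@]2(C)CC(=O)OC(C)(C)C | intermediate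
9 | 2-[(1S)-6-methoxy-1,5-dimethyl-2-methylidene-1,2,3,4-tetrahydronaphthalen-1-yl]ethan-1-ol | COc1ccc2c(c1C)CCC(=C)[C@]2(C)CCO | intermediate
10 | 2-[(1S,2R)-6-methoxy-1,2,5-trimethyl-1,2,3,4-tetrahydronaphthalen-1-yl]ethan-1-ol | C[C@@H]1CCc2c(C)c(OC)ccc2[C@@]1(C)CCO | intermediate
11 | (5S,6R)-5-(2-hydroxyethyl)-1,5,6-trimethyl-5,6,7,8-tetrahydronaphthalen-2-ol | C[C@@H]1CCc2c(C)c(O)ccc2[C@@]1(C)CCO | intermediate
12 | (5S,6R)-5-{2-[(tert-butyldiphenylsilyl)oxy]ethyl}-1,5,6-trimethyl-5,6,7,8-tetrahydronaphthalen-2-ol | C[C@@H]1CCc2c(C)c(O)ccc2[C@@]1(C)CCO[Si](c3ccccc3)(c3ccccc3)C(C)(C)C | intermediate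
13 | (4aS,5S,6R)-5-{2-[(tert-butyldiphenylsilyl)oxy]ethyl}-4a-hydroxy-1,5,6-trimethyl-5,6,7,8-tetrahydronaphthalen-2(4aH)-one | C[C@@H]1CCC2=C(C)C(=O)C=C[C@]2(O)[C@@]1(C)CCO[Si](c3ccccc3)(c3ccccc3)C(C)(C)C | intermediate
14 | zwitterion with a C4–C5–C9 cyclopropane (OH endo) and a C6–C7–C8 oxyallyl cation | C[C@@H]1CC[C@@]23[C@@H](C=C([O-])[C+]2C)[C@]3(O)[C@@]1(C)CCO[Si](c4ccccc4)(c4ccccc4)C(C)(C)C | intermediate
15 | (3aR,5S,6R)-5-{2-[(tert-butyldiphenylsilyl)oxy]ethyl}-1,5,6-trimethyl-3,3a,5,6,7,8-hexahydroazulene-2,4-dione | C[C@@H]1CCC2=C(C)C(=O)C[C@H]2C(=O)[C@@]1(C)CCO[Si](c3ccccc3)(c3ccccc3)C(C)(C)C | intermediate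
16 | potassium dienolate of 15 (C5 deprotonated) | [K+].C[C@@H]1CCC2=C(CC([O-])=C2C)C(=O)[C@@]1(C)CCO[Si](c3ccccc3)(c3ccccc3)C(C)(C)C | intermediate
17 | (5S,6R)-5-{2-[(tert-butyldiphenylsilyl)oxy]ethyl}-1,1,5,6-tetramethyl-1,3,5,6,7,8-hexahydroazulene-2,4-dione | C[C@@H]1CCC2=C(CC(=O)C2(C)C)C(=O)[C@@]1(C)CCO[Si](c3ccccc3)(c3ccccc3)C(C)(C)C | intermediate
18 | (3aR,5S,6R,8aS)-5-{2-[(tert-butyldiphenylsilyl)oxy]ethyl}-3a,8a-epoxy-1,1,5,6-tetramethyloctahydroazulene-2,4-dione | C[C@@H]1CC[C@@]23O[C@@]2(CC(=O)C3(C)C)C(=O)[C@@]1(C)CCO[Si](c4ccccc4)(c4ccccc4)C(C)(C)C | intermediate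
19 | (3aR,5S,6R,8aR)-5-{2-[(tert-butyldiphenylsilyl)oxy]ethyl}-8a-hydroxy-1,1,5,6-tetramethyloctahydroazulene-2,4-dione | C[C@@H]1CC[C@@]2(O)[C@@H](CC(=O)C2(C)C)C(=O)[C@@]1(C)CCO[Si](c3ccccc3)(c3ccccc3)C(C)(C)C | intermediate
20 | (3aR,5S,6R,8aR)-8a-hydroxy-5-(2-hydroxyethyl)-1,1,5,6-tetramethyloctahydroazulene-2,4-dione | C[C@@H]1CC[C@@]2(O)[C@@H](CC(=O)C2(C)C)C(=O)[C@@]1(C)CCO | intermediate
21 | (3aR,5S,6R,8aR)-8a-hydroxy-5-(2-iodoethyl)-1,1,5,6-tetramethyloctahydroazulene-2,4-dione | C[C@@H]1CC[C@@]2(O)[C@@H](CC(=O)C2(C)C)C(=O)[C@@]1(C)CCI | intermediate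
22 | 4-bromofuran-2(5H)-one | O=C1C=C(Br)CO1 | starting material
23 | alkylzinc iodide derived from 21 | C[C@@H]1CC[C@@]2(O)[C@@H](CC(=O)C2(C)C)C(=O)[C@@]1(C)CC[Zn]I | intermediate
24 | 4-{2-[(3aR,5S,6R,8aR)-8a-hydroxy-1,1,5,6-tetramethyl-2,4-dioxodecahydroazulen-5-yl]ethyl}furan-2(5H)-one | C[C@@H]1CC[C@@]2(O)[C@@H](CC(=O)C2(C)C)C(=O)[C@@]1(C)CCC1=CC(=O)OC1 | intermediate
25 | 4-{2-[(2R,3aR,5S,6R,8aR)-2,8a-dihydroxy-1,1,5,6-tetramethyl-4-oxodecahydroazulen-5-yl]ethyl}furan-2(5H)-one | C[C@@H]1CC[C@@]2(O)[C@@H](C[C@@H](O)C2(C)C)C(=O)[C@@]1(C)CCC1=CC(=O)OC1 | target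

**Count**
Total steps: 17. Longest linear sequence: 17 steps (1 to 25).

**Steps most likely to fail**

Step 10. The excited dienone or zwitterion 14 may leak into other channels. These include a 1,4-sigmatropic shift of the cyclopropane, homolysis of the C9–C10 bond with rearomatisation, opening of the C5–C9 bond, and secondary photolysis on over-irradiation.
The fallback uses only known reaction types. It sets out from alcohol 10 and returns at enedione 15.
- Birch reduction of 10 (Li, NH3, t-BuOH, THF, −78 °C) should give the 5,8-dihydroanisole alcohol F1, which keeps the tetrasubstituted C4=C9 alkene.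
- Silylation (TBDPSCl, imidazole, CH2Cl2) gives the dihydroanisole silyl ether F2.
- Mild enol ether hydrolysis (oxalic acid, aq THF) gives the β,γ-unsaturated ketone F3.
- Ozonolysis (O3, CH2Cl2, −78 °C; Me2S) cuts C4=C9 to the ten-membered triketone F4.
- Intramolecular aldol condensation (piperidine, AcOH, toluene, reflux) of C5 onto the C4 carbonyl forms the same C4–C5 bond. Loss of water toward C8 then delivers 15, whose high acidity makes it the thermodynamic sink.

Step 12. Oxygen transfer to the hindered, electron-poor tetrasubstituted alkene may be sluggish, and the remote C10 substituents may discriminate poorly between the two faces.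
The fallback replaces conformational control by reagent control followed by hydroxyl direction. It sets out from 17 and returns at 18.
- Corey–Bakshi–Shibata reduction of the C7 ketone uses (R)-Me-CBS and BH3·SMe2 in THF at −20 °C. Quaternary C8 acts as the large group and C6H2 as the small one, and the hindered C9 enone is left alone. This should give the 7α-alcohol F6.
- Hydroxyl-directed epoxidation of this cyclopent-3-enol (VO(acac)2, t-BuOOH, CH2Cl2) places the oxygen syn to the OH, on the α face, and gives the epoxy alcohol F7.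
- Dess–Martin oxidation restores the C7 ketone of 18.

Step 9. Capture of the oxidised phenol by water at the para carbon, which is flanked by quaternary C10, may be slow. Ortho attack, participation of the side-chain oxygen, or oligomerisation could then compete.
The fallback replaces the cationic pathway by singlet oxygen. It sets out from 12 and returns at 13.
- Treatment of 12 with KHSO5 (as 2KHSO5·KHSO4·K2SO4) and NaHCO3 in MeCN/H2O generates singlet oxygen. This small reagent should add para to the phenolate oxygen to give the para-peroxyquinol F5.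
- Reduction of the O–O bond with Me2S gives 13.

**Further compounds**
F1 | step 10 | 2-[(1S,2R)-6-methoxy-1,2,5-trimethyl-1,2,3,4,5,8-hexahydronaphthalen-1-yl]ethan-1-ol (epimers at the ring CHMe next to the enol ether) | C[C@@H]1CCC2=C(CC=C(OC)C2C)[C@@]1(C)CCO
F2 | step 10 | tert-butyldiphenylsilyl ether of F1 | C[C@@H]1CCC2=C(CC=C(OC)C2C)[C@@]1(C)CCO[Si](c3ccccc3)(c3ccccc3)C(C)(C)C
F3 | step 10 | (5S,6R)-5-{2-[(tert-butyldiphenylsilyl)oxy]ethyl}-1,5,6-trimethyl-3,4,5,6,7,8-hexahydronaphthalen-2(1H)-one (C1 epimers) | C[C@@H]1CCC2=C(CCC(=O)C2C)[C@@]1(C)CCO[Si](c3ccccc3)(c3ccccc3)C(C)(C)C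
F4 | step 10 | (7S,8R)-7-{2-[(tert-butyldiphenylsilyl)oxy]ethyl}-2,7,8-trimethylcyclodecane-1,3,6-trione (C2 epimers) | C[C@@H]1CCC(=O)C(C)C(=O)CCC(=O)[C@@]1(C)CCO[Si](c3ccccc3)(c3ccccc3)C(C)(C)C
F5 | step 9 | (4aS,5S,6R)-5-{2-[(tert-butyldiphenylsilyl)oxy]ethyl}-4a-hydroperoxy-1,5,6-trimethyl-5,6,7,8-tetrahydronaphthalen-2(4aH)-one | C[C@@H]1CCC2=C(C)C(=O)C=C[C@]2(OO)[C@@]1(C)CCO[Si](c3ccccc3)(c3ccccc3)C(C)(C)C
F6 | step 12 | (2S,5S,6R)-5-{2-[(tert-butyldiphenylsilyl)oxy]ethyl}-2-hydroxy-1,1,5,6-tetramethyl-2,3,5,6,7,8-hexahydroazulen-4(1H)-one | C[C@@H]1CCC2=C(C[C@H](O)C2(C)C)C(=O)[C@@]1(C)CCO[Si](c3ccccc3)(c3ccccc3)C(C)(C)C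
F7 | step 12 | (2S,3aR,5S,6R,8aS)-5-{2-[(tert-butyldiphenylsilyl)oxy]ethyl}-3a,8a-epoxy-2-hydroxy-1,1,5,6-tetramethyloctahydroazulen-4(1H)-one | C[C@@H]1CC[C@@]23O[C@@]2(C[C@H](O)C3(C)C)C(=O)[C@@]1(C)CCO[Si](c4ccccc4)(c4ccccc4)C(C)(C)C
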